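**Plan**
- Retrosynthesis first removes the prenyl and butyryl C–C bonds on ring A and the acetyl C–C bond on ring B, then dismantles ring B across C1'–C6', C2'–C3' and C5'–C6'.
- This is possible because ring B is a hexasubstituted benzene with oxygen on the alternating carbons C2', C4', C6' in three different states and carbon on C1', C3', C5'. The pieces are a silyl ynol ether carrying the ring A benzyl group and 3-benzyloxy-4-methylcyclobutenone.
- Forward: the tribenzyl ether of ring A is brominated, propargylated and oxidised to the siloxyalkyne; the cyclobutenone comes from methylketene and benzyl ethynyl ether.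
- Ring B is the only ring made: heating the two fragments closes it with C6'–OH free (then OMe), C2'–O silylated and C4'–O benzylated.
- Acetyl then goes on C3' by phenol-directed formylation, methyl addition and oxidation; butyryl on ring A, hydrogenolysis and prenylation follow, prenylation last because the alkene would not survive hydrogenolysis.
- Stereochemistry: the target is achiral; the racemic centres of the cyclobutenone, of two benzannulation intermediates and of a carbinol are erased by aromatisation or oxidation.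

Key step: step 8

Remark: ring B locants follow the target (C1' bears the bridging CH2, then C2' OH, C3' acetyl, C4' OH, C5' methyl, C6' OMe); 1,3,5-tris(benzyloxy)benzene is taken as a purchasable compound.

**Route**

Step 1
Reactants: 1 1,3,5-tris(benzyloxy)benzene
Product: 2 1,3,5-tris(benzyloxy)-2-bromobenzene
Conditions: NBS (1.0 equiv), CH2Cl2, −78 → 0 °C
Reagents that add atoms: N-bromosuccinimide, O=C1CCC(=O)N1Br
Why: Electrophilic aromatic bromination of a triply activated arene whose three free positions are equivalent, so one equivalent of NBS at low temperature should stop at the monobromide.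

Step 2
Reactants: 2 1,3,5-tris(benzyloxy)-2-bromobenzene; 3 3-bromo-1-(trimethylsilyl)prop-1-yne
Product: 5 trimethyl[3-[2,4,6-tris(benzyloxy)phenyl]prop-1-yn-1-yl]silane, via aryllithium 4 (not isolated)
Conditions: n-BuLi, THF, −78 °C; then CuI (10 mol %) and 3, −78 → 0 °C
Reagents that add atoms: none
Why: Bromine–lithium exchange outruns benzylic deprotonation at −78 °C, and copper-catalysed SN2 alkylation with the silyl-capped propargylic bromide should avoid both acetylide formation and allene formation.

Step 3
Reactants: 5 trimethyl[3-[2,4,6-tris(benzyloxy)phenyl]prop-1-yn-1-yl]silane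
Product: 6 1,3,5-tris(benzyloxy)-2-(prop-2-yn-1-yl)benzene
Conditions: K2CO3 (0.2 equiv), MeOH–THF, rt
Reagents that add atoms: none
Why: Base-catalysed methanolysis of the alkynyl C–Si bond (protodesilylation) is mild enough to leave the benzyl ethers and the propargylic CH2 untouched.

Step 4
Reactants: 6 1,3,5-tris(benzyloxy)-2-(prop-2-yn-1-yl)benzene
Product: 9 tri(propan-2-yl)[[3-[2,4,6-tris(benzyloxy)phenyl]prop-1-yn-1-yl]oxy]silane, via lithium acetylide 7 (not isolated), via lithium ynolate 8 (not isolated)
Conditions: n-BuLi, THF, −78 °C; t-BuOOLi (from t-BuOOH and LiN(SiMe3)2, THF, −78 °C), −78 → 0 °C; then i-Pr3SiOTf, −78 → 0 °C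
Reagents that add atoms: tert-butyl hydroperoxide, CC(C)(C)OO; triisopropylsilyl trifluoromethanesulfonate, CC(C)[Si](OS(=O)(=O)C(F)(F)F)(C(C)C)C(C)C
Why: Electrophilic oxygenation of a lithium acetylide by lithium tert-butyl peroxide gives the lithium ynolate, which a bulky silyl triflate should capture on oxygen to give the silyl ynol ether.

Step 5
Reactants: 10 benzyl alcohol; 11 trichloroethylene
Product: 14 benzyl (E)-1,2-dichlorovinyl ether, via potassium benzyloxide 12 (not isolated), via dichloroacetylene 13 (not isolated)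
Conditions: KH, THF, 0 °C; then 11, −40 °C → rt
Reagents that add atoms: none
Why: Elimination–addition vinylic substitution, in which the alkoxide removes HCl from trichloroethylene and then adds anti across the dichloroacetylene so formed, which is why the (E)-dichlorovinyl ether should result.

Step 6
Reactants: 14 benzyl (E)-1,2-dichlorovinyl ether
Product: 17 benzyl ethynyl ether, via chloroalkynyl ether 15 (not isolated), via lithium alkoxyacetylide 16 (not isolated)
Conditions: n-BuLi (2.2 equiv), Et2O, −78 °C; MeOH, −78 °C; cold aqueous work-up, used at once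
Reagents that add atoms: none
Why: Base-induced β-elimination of HCl followed by chlorine–lithium exchange gives the lithium alkoxyacetylide, and protonation at −78 °C keeps the benzyl ynol ether below the temperature at which it rearranges.

Step 7
Reactants: 17 benzyl ethynyl ether; 18 propanoyl chloride
Product: 20 (±)-3-(benzyloxy)-4-methylcyclobut-2-en-1-one, via methylketene 19 (not isolated)
Conditions: 18 (slow addition), Et3N, Et2O, 0 °C → rt
Reagents that add atoms: none
Why: In this [2+2] cycloaddition of an aldoketene made in situ with an ynol ether, the ketene carbonyl carbon bonds to the unsubstituted, nucleophilic alkyne carbon, so the alkoxy group ends at C3 and the methyl-bearing carbon at C4, whose stereocentre forms racemic and is erased in step 8.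

Step 8
Reactants: 9 tri(propan-2-yl)[[3-[2,4,6-tris(benzyloxy)phenyl]prop-1-yn-1-yl]oxy]silane; 20 (±)-3-(benzyloxy)-4-methylcyclobut-2-en-1-one
Product: 25 3-(benzyloxy)-2-methyl-5-[tri(propan-2-yl)silyloxy]-6-[[2,4,6-tris(benzyloxy)phenyl]methyl]phenol, via vinylketene 21 (not isolated), via vinylcyclobutenone 22 (not isolated), via dienylketene 23 (not isolated), via cyclohexadienone 24 (not isolated)
Conditions: 20 (1.3 equiv), PhMe, 80 → 110 °C, sealed tube
Reagents that add atoms: none
Why: Proposed new method: on heating, the cyclobutenone should open by a conrotatory 4π electrocyclic reaction (methyl rotating outward) to the 3-benzyloxy vinylketene, whose ketene C=C adds to the siloxyalkyne in a [2+2] sense (bonds C1'–C6' and C2'–C3'); the 4-vinylcyclobutenone so formed opens again to a dienylketene, which closes ring B by a thermal disrotatory 6π electrocyclisation (bond C5'–C6') and tautomerises to the phenol. The closest known reaction type is the Danheiser benzannulation of alkyl- or aryl-substituted cyclobutenones with siloxyalkynes; untested is a 3-alkoxycyclobutenone as the vinylketene source, which would turn the usual resorcinol product into a phloroglucinol with three differently capped oxygens. The vinylogous-ester donor should slow the first ring opening without blocking it, because the reversible opening is drained by irreversible capture of the ketene by the electron-rich alkyne. No stereocentre is created, since the racemic centres of 20, 22 and 24 vanish on aromatisation. The selectivity needed is the regiochemistry of the [2+2] step, secured by the polarisation of the siloxyalkyne: its nucleophilic carbon, the one bearing the ring A benzyl group, bonds to the ketene carbonyl carbon, so the CH2 group sits between the free phenol and the silyl ether. The former ketene oxygen emerges as the only free hydroxyl, flanked by methyl and benzyl, which singles out the C6' oxygen for methylation.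

Step 9
Reactants: 25 3-(benzyloxy)-2-methyl-5-[tri(propan-2-yl)silyloxy]-6-[[2,4,6-tris(benzyloxy)phenyl]methyl]phenol
Product: 26 [5-(benzyloxy)-3-methoxy-4-methyl-2-[[2,4,6-tris(benzyloxy)phenyl]methyl]phenoxy]tri(propan-2-yl)silane
Conditions: MeI, K2CO3, acetone, 56 °C
Reagents that add atoms: iodomethane, CI
Why: Williamson O-methylation of the only free phenol, under conditions to which the bulky aryl silyl ether and the benzyl ethers are inert.

Step 10
Reactants: 26 [5-(benzyloxy)-3-methoxy-4-methyl-2-[[2,4,6-tris(benzyloxy)phenyl]methyl]phenoxy]tri(propan-2-yl)silane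
Product: 27 5-(benzyloxy)-3-methoxy-4-methyl-2-[[2,4,6-tris(benzyloxy)phenyl]methyl]phenol
Conditions: Bu4NF, THF, 0 °C
Reagents that add atoms: none
Why: Fluoride-induced cleavage of the aryl silyl ether, driven by the Si–F bond strength, should free the C2' phenol without touching benzyl or methyl ethers.

Step 11
Reactants: 27 5-(benzyloxy)-3-methoxy-4-methyl-2-[[2,4,6-tris(benzyloxy)phenyl]methyl]phenol
Product: 28 6-(benzyloxy)-2-hydroxy-4-methoxy-5-methyl-3-[[2,4,6-tris(benzyloxy)phenyl]methyl]benzaldehyde
Conditions: MgCl2, Et3N, (CH2O)n, MeCN, 80 °C; then 1 M HCl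
Reagents that add atoms: paraformaldehyde (as formaldehyde), C=O
Why: In the Casnati–Skattebøl ortho-formylation the magnesium phenoxide delivers formaldehyde to its only free ortho carbon (C3') and a second formaldehyde oxidises the benzylic alkoxide, so the ether-only ring A cannot compete.

Step 12
Reactants: 28 6-(benzyloxy)-2-hydroxy-4-methoxy-5-methyl-3-[[2,4,6-tris(benzyloxy)phenyl]methyl]benzaldehyde
Product: 29 (±)-3-(benzyloxy)-2-(1-hydroxyethyl)-5-methoxy-4-methyl-6-[[2,4,6-tris(benzyloxy)phenyl]methyl]phenol
Conditions: MeMgBr (3 equiv), THF, −78 → 0 °C; aq NH4Cl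
Reagents that add atoms: methylmagnesium bromide, C[Mg]Br
Why: Grignard addition to the salicylaldehyde, after the first equivalent has deprotonated the phenol, should give the benzylic carbinol as a racemate whose stereocentre is removed in step 13.

Step 13
Reactants: 29 (±)-3-(benzyloxy)-2-(1-hydroxyethyl)-5-methoxy-4-methyl-6-[[2,4,6-tris(benzyloxy)phenyl]methyl]phenol
Product: 30 1-[6-(benzyloxy)-2-hydroxy-4-methoxy-5-methyl-3-[[2,4,6-tris(benzyloxy)phenyl]methyl]phenyl]ethan-1-one
Conditions: MnO2 (excess), CH2Cl2, rt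
Reagents that add atoms: none
Why: MnO2 oxidation of an electron-rich benzylic alcohol should give the hydrogen-bonded ortho-hydroxy aryl ketone and leave ethers and the diarylmethane alone.

Step 14
Reactants: 30 1-[6-(benzyloxy)-2-hydroxy-4-methoxy-5-methyl-3-[[2,4,6-tris(benzyloxy)phenyl]methyl]phenyl]ethan-1-one
Product: 31 1-[3-[[3-acetyl-4-(benzyloxy)-2-hydroxy-6-methoxy-5-methylphenyl]methyl]-2,4,6-tris(benzyloxy)phenyl]butan-1-one
Conditions: n-PrCO2H and (CF3CO)2O (1.1 equiv each, premixed), CH2Cl2, 0 °C → rt; aq NaHCO3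
Reagents that add atoms: butanoic acid, CCCC(=O)O
Why: In this Friedel–Crafts acylation by the mixed butanoic trifluoroacetic anhydride, ring B is fully substituted, so only the two equivalent activated positions of ring A can react and the first acyl group deactivates the ring against a second.

Step 15
Reactants: 31 1-[3-[[3-acetyl-4-(benzyloxy)-2-hydroxy-6-methoxy-5-methylphenyl]methyl]-2,4,6-tris(benzyloxy)phenyl]butan-1-one
Product: 32 1-[3-[(3-acetyl-2,4-dihydroxy-6-methoxy-5-methylphenyl)methyl]-2,4,6-trihydroxyphenyl]butan-1-one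
Conditions: H2 (1 atm), 10% Pd/C, EtOAc–MeOH, rt
Reagents that add atoms: none
Why: Catalytic hydrogenolysis should cleave all four benzylic C–O bonds, while the hydrogen-bonded aryl ketones and the diarylmethane are not reduced under these mild conditions.

Step 16
Reactants: 32 1-[3-[(3-acetyl-2,4-dihydroxy-6-methoxy-5-methylphenyl)methyl]-2,4,6-trihydroxyphenyl]butan-1-one
Product: 33 1-[3-[(3-acetyl-2,4-dihydroxy-6-methoxy-5-methylphenyl)methyl]-2,4,6-trihydroxy-5-(3-methylbut-2-en-1-yl)phenyl]butan-1-one
Conditions: prenyl bromide (1.1 equiv), 10% aq KOH, 0 °C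
Reagents that add atoms: 1-bromo-3-methylbut-2-ene, CC(C)=CCBr
Why: C-alkylation of an acylphloroglucinol phenoxide in water, where the ambident anion reacts at carbon and the only unsubstituted aromatic carbon in the molecule is C5 of ring A.

**Compound list**

1 | 1,3,5-tris(benzyloxy)benzene | c1ccc(COc2cc(OCc3ccccc3)cc(OCc3ccccc3)c2)cc1 | starting material
2 | 1,3,5-tris(benzyloxy)-2-bromobenzene | Brc1c(OCc2ccccc2)cc(OCc2ccccc2)cc1OCc1ccccc1 | intermediate
3 | 3-bromo-1-(trimethylsilyl)prop-1-yne | C[Si](C)(C)C#CCBr | starting material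
4 | [2,4,6-tris(benzyloxy)phenyl]lithium | [Li]c1c(OCc2ccccc2)cc(OCc2ccccc2)cc1OCc1ccccc1 | intermediate
5 | trimethyl[3-[2,4,6-tris(benzyloxy)phenyl]prop-1-yn-1-yl]silane | C[Si](C)(C)C#CCc1c(OCc2ccccc2)cc(OCc2ccccc2)cc1OCc1ccccc1 | intermediate
6 | 1,3,5-tris(benzyloxy)-2-(prop-2-yn-1-yl)benzene | C#CCc1c(OCc2ccccc2)cc(OCc2ccccc2)cc1OCc1ccccc1 | intermediate
7 | lithium 3-[2,4,6-tris(benzyloxy)phenyl]prop-1-yn-1-ide | [Li]C#CCc1c(OCc2ccccc2)cc(OCc2ccccc2)cc1OCc1ccccc1 | intermediate
8 | lithium 3-[2,4,6-tris(benzyloxy)phenyl]prop-1-yn-1-olate | [Li]OC#CCc1c(OCc2ccccc2)cc(OCc2ccccc2)cc1OCc1ccccc1 | intermediate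
9 | tri(propan-2-yl)[[3-[2,4,6-tris(benzyloxy)phenyl]prop-1-yn-1-yl]oxy]silane | CC(C)[Si](OC#CCc1c(OCc2ccccc2)cc(OCc2ccccc2)cc1OCc1ccccc1)(C(C)C)C(C)C | intermediate
10 | benzyl alcohol | OCc1ccccc1 | starting material
11 | trichloroethylene | ClC=C(Cl)Cl | starting material
12 | potassium benzyloxide | [K+].[O-]Cc1ccccc1 | intermediate
13 | dichloroacetylene | ClC#CCl | intermediate
14 | benzyl (E)-1,2-dichlorovinyl ether | Cl/C=C(/Cl)OCc1ccccc1 | intermediate
15 | benzyl chloroethynyl ether | ClC#COCc1ccccc1 | intermediate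
16 | lithium (benzyloxy)acetylide | [Li]C#COCc1ccccc1 | intermediate
17 | benzyl ethynyl ether | C#COCc1ccccc1 | intermediate
18 | propanoyl chloride | CCC(=O)Cl | starting material
19 | methylketene (prop-1-en-1-one) | CC=C=O | intermediate
20 | (±)-3-(benzyloxy)-4-methylcyclobut-2-en-1-one | CC1C(=O)C=C1OCc1ccccc1 | intermediate
21 | (3Z)-3-(benzyloxy)penta-1,3-dien-1-one | O=C=C/C(OCc1ccccc1)=C/C | intermediate
22 | (±)-4-[(1Z)-1-(benzyloxy)prop-1-en-1-yl]-3-[tri(propan-2-yl)silyloxy]-2-[[2,4,6-tris(benzyloxy)phenyl]methyl]cyclobut-2-en-1-one | O=C1C(Cc2c(OCc3ccccc3)cc(OCc3ccccc3)cc2OCc2ccccc2)=C(O[Si](C(C)C)(C(C)C)C(C)C)C1/C(OCc1ccccc1)=C/C | intermediate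
23 | (3E,5Z)-5-(benzyloxy)-3-[tri(propan-2-yl)silyloxy]-2-[[2,4,6-tris(benzyloxy)phenyl]methyl]hepta-1,3,5-trien-1-one | O=C=C(Cc1c(OCc2ccccc2)cc(OCc2ccccc2)cc1OCc1ccccc1)/C(O[Si](C(C)C)(C(C)C)C(C)C)=C\C(OCc1ccccc1)=C\C | intermediate
24 | (±)-5-(benzyloxy)-6-methyl-3-[tri(propan-2-yl)silyloxy]-2-[[2,4,6-tris(benzyloxy)phenyl]methyl]cyclohexa-2,4-dien-1-one | O=C1C(Cc2c(OCc3ccccc3)cc(OCc3ccccc3)cc2OCc2ccccc2)=C(O[Si](C(C)C)(C(C)C)C(C)C)C=C(OCc2ccccc2)C1C | intermediate
25 | 3-(benzyloxy)-2-methyl-5-[tri(propan-2-yl)silyloxy]-6-[[2,4,6-tris(benzyloxy)phenyl]methyl]phenol | Cc1c(O)c(Cc2c(OCc3ccccc3)cc(OCc3ccccc3)cc2OCc2ccccc2)c(O[Si](C(C)C)(C(C)C)C(C)C)cc1OCc1ccccc1 | intermediate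
26 | [5-(benzyloxy)-3-methoxy-4-methyl-2-[[2,4,6-tris(benzyloxy)phenyl]methyl]phenoxy]tri(propan-2-yl)silane | Cc1c(OC)c(Cc2c(OCc3ccccc3)cc(OCc3ccccc3)cc2OCc2ccccc2)c(O[Si](C(C)C)(C(C)C)C(C)C)cc1OCc1ccccc1 | intermediate
27 | 5-(benzyloxy)-3-methoxy-4-methyl-2-[[2,4,6-tris(benzyloxy)phenyl]methyl]phenol | Cc1c(OC)c(Cc2c(OCc3ccccc3)cc(OCc3ccccc3)cc2OCc2ccccc2)c(O)cc1OCc1ccccc1 | intermediate
28 | 6-(benzyloxy)-2-hydroxy-4-methoxy-5-methyl-3-[[2,4,6-tris(benzyloxy)phenyl]methyl]benzaldehyde | Cc1c(OC)c(Cc2c(OCc3ccccc3)cc(OCc3ccccc3)cc2OCc2ccccc2)c(O)c(C=O)c1OCc1ccccc1 | intermediate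
29 | (±)-3-(benzyloxy)-2-(1-hydroxyethyl)-5-methoxy-4-methyl-6-[[2,4,6-tris(benzyloxy)phenyl]methyl]phenol | CC(O)c1c(O)c(Cc2c(OCc3ccccc3)cc(OCc3ccccc3)cc2OCc2ccccc2)c(OC)c(C)c1OCc1ccccc1 | intermediate
30 | 1-[6-(benzyloxy)-2-hydroxy-4-methoxy-5-methyl-3-[[2,4,6-tris(benzyloxy)phenyl]methyl]phenyl]ethan-1-one | CC(=O)c1c(O)c(Cc2c(OCc3ccccc3)cc(OCc3ccccc3)cc2OCc2ccccc2)c(OC)c(C)c1OCc1ccccc1 | intermediate
31 | 1-[3-[[3-acetyl-4-(benzyloxy)-2-hydroxy-6-methoxy-5-methylphenyl]methyl]-2,4,6-tris(benzyloxy)phenyl]butan-1-one | CCCC(=O)c1c(OCc2ccccc2)cc(OCc2ccccc2)c(Cc2c(O)c(C(C)=O)c(OCc3ccccc3)c(C)c2OC)c1OCc1ccccc1 | intermediate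
32 | 1-[3-[(3-acetyl-2,4-dihydroxy-6-methoxy-5-methylphenyl)methyl]-2,4,6-trihydroxyphenyl]butan-1-one | CCCC(=O)c1c(O)cc(O)c(Cc2c(O)c(C(C)=O)c(O)c(C)c2OC)c1O | intermediate
33 | 1-[3-[(3-acetyl-2,4-dihydroxy-6-methoxy-5-methylphenyl)methyl]-2,4,6-trihydroxy-5-(3-methylbut-2-en-1-yl)phenyl]butan-1-one | CCCC(=O)c1c(O)c(CC=C(C)C)c(O)c(Cc2c(O)c(C(C)=O)c(O)c(C)c2OC)c1O | target

**Count and risks**

Total step count: 16. Longest linear sequence: 13 steps (steps 1–4, 8, 9–16, from compound 1).

Steps most likely to fail:

1. Step 8 (Proposed new method). The donor-substituted cyclobutenone may not open to the vinylketene at a temperature the siloxyalkyne tolerates, or the vinylketene may dimerise or acylate the product phenol faster than the alkyne captures it. The fallback gives up the benzannulation and joins a classically made ring B to ring A through an ortho-quinone methide; it sets out from 1 and comes back at 32. Acylation of 1 as in step 14 should give 1-[2,4,6-tris(benzyloxy)phenyl]butan-1-one F1, and hydrogenolysis as in step 15 should give 1-(2,4,6-trihydroxyphenyl)butan-1-one F2. Separately, purchased 2-methylbenzene-1,3,5-triol is C-acetylated (Ac2O, BF3·OEt2) to 1-(2,4,6-trihydroxy-3-methylphenyl)ethan-1-one F3. Methylation of its non-chelated para hydroxyl (Me2SO4, K2CO3, acetone) gives 1-(2,6-dihydroxy-4-methoxy-3-methylphenyl)ethan-1-one F4. A Mannich reaction at its last free ring carbon (CH2O, Me2NH, EtOH) gives 1-[3-[(dimethylamino)methyl]-2,6-dihydroxy-4-methoxy-5-methylphenyl]ethan-1-one F5. Heating F5 with an excess of F2 in dioxane at 100 °C expels dimethylamine to form 2-acetyl-3-hydroxy-5-methoxy-4-methyl-6-methylidenecyclohexa-2,4-dien-1-one F6, which F2 should capture at carbon to give 32; the route resumes at step 16.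

2. Step 7. The benzyl ynol ether may be lost by sigmatropic rearrangement or polymerisation, and methylketene may dimerise, before the cycloaddition takes place. The fallback sets out from 18 and comes back at 20. With purchased ethoxyacetylene, a robust ynol ether that can be used in large excess, the conditions of step 7 should give 3-ethoxy-4-methylcyclobut-2-en-1-one F7. Acid-catalysed exchange of the vinylogous ester with benzyl alcohol 10 (pyridinium p-toluenesulfonate, benzene, removal of ethanol) then gives 20. This exchange must be run strictly anhydrous and under mild acid so that the double bond does not drift toward the methyl-bearing carbon.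

3. Step 16. The polyphenoxide may be alkylated on oxygen or twice on carbon with dearomatisation, and the methylene bridge may scramble in base. The fallback sets out from 32 and comes back at 33. It replaces phenoxide alkylation by electrophilic aromatic substitution with a prenyl cation (2-methylbut-3-en-2-ol, BF3·OEt2, dioxane, rt, short reaction time to limit chroman formation), in which O-alkylation cannot occur; it makes no compound outside the list (F0).

**Further compounds**

F1 | step 8 | 1-[2,4,6-tris(benzyloxy)phenyl]butan-1-one | CCCC(=O)c1c(OCc2ccccc2)cc(OCc2ccccc2)cc1OCc1ccccc1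
F2 | step 8 | 1-(2,4,6-trihydroxyphenyl)butan-1-one | CCCC(=O)c1c(O)cc(O)cc1O
F3 | step 8 | 1-(2,4,6-trihydroxy-3-methylphenyl)ethan-1-one | CC(=O)c1c(O)cc(O)c(C)c1O
F4 | step 8 | 1-(2,6-dihydroxy-4-methoxy-3-methylphenyl)ethan-1-one | CC(=O)c1c(O)cc(OC)c(C)c1O
F5 | step 8 | 1-[3-[(dimethylamino)methyl]-2,6-dihydroxy-4-methoxy-5-methylphenyl]ethan-1-one | CC(=O)c1c(O)c(CN(C)C)c(OC)c(C)c1O
F6 | step 8 | 2-acetyl-3-hydroxy-5-methoxy-4-methyl-6-methylidenecyclohexa-2,4-dien-1-one | C=C1C(=O)C(C(C)=O)=C(O)C(C)=C1OC
F7 | step 7 | 3-ethoxy-4-methylcyclobut-2-en-1-one | CCOC1=CC(=O)C1C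
F0 | step 16 | none | none
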